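## Structural features

The target is a C2-symmetric C30 compound. Two identical cyclohex-3-en-1-ol rings are joined through their C4 atoms by an (E,E)-buta-1,3-diene, so the two ring alkenes and the linker form one conjugated tetraene. In each ring the secondary carbinol C1 (R) stands next to the quaternary carbon C2 (S), which carries a methyl group and a 2-(3,3-dimethyloxiran-2-yl)ethyl chain; the hydroxyl is cis to that chain. The third stereocentre, the oxirane CH (R), lies four bonds from C2 and cannot be controlled by the ring. The fragile groups are the trisubstituted epoxides (acid, Lewis acid, and the cis-hydroxyl as an internal nucleophile) and the tetraene (light, oxygen, acid). The real difficulty is the all-carbon quaternary stereocentre wedged between the carbinol and the ring alkene CH, together with placing the sp2 carbon C4 that carries the linker. The key step exploits the three-carbon unit C1–C6–C5, which starts next to C2 and ends at C4. It is stored as a cyclopropanol on C2 and released as a ketone homoenolate that bonds C5 to C4. Because of the symmetry, one monomer line serves both halves.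

## Logic of the disconnections

23 is cut at the central C(sp2)–C(sp2) single bond of the butadiene linker, giving 21 and 22. Both halves are identical, so the cut halves the problem. The forward coupling must keep both E alkenes and tolerate free hydroxyls and epoxides.

21 and 22 are each cut at the exocyclic CH=CH bond and traced to the one aldehyde 20. A single precursor then feeds both partners. The forward one-carbon olefinations must be E-selective.

20 is simplified to 19 by removing the oxirane oxygen. At this stage the ring alkene is conjugated to the formyl group and electron-poor, so only the side-chain alkene is nucleophilic. The forward step needs reagent control, since the ring cannot direct a centre this remote.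

19 is traced through 18 and 17 to 16 without cutting a skeletal bond (formyl to hydroxymethyl, silyl ether back on, C1–H removed). The forward hydride delivery must set C1 relative to the fixed C2, by reagent control, because methyl and chain on C2 differ too little for substrate control.

16 is cut at the C4–C5 ring bond, giving 15. This opens the only ring and reduces the problem to an acyclic quaternary carbon bearing a cyclopropanol and a cis-iodoalkene. The forward step needs iodine cis to the quaternary carbon and reductive elimination faster than β-hydride elimination. The configuration at the quaternary carbon and the alkene geometry of 15 and 16 were checked against 23 and agree with it.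

15 is cut at both bonds from the carbinol carbon to the cyclopropane CH2 groups, giving 13 and 14. The three-membered ring becomes an ester plus a two-carbon dianion equivalent. The forward step must tolerate a hindered ester and a vinylic iodide.

13 is traced through 12 to 10 (O–Si, then C–I and the vinylic C–H, via 11). The alkene becomes an alkyne, and its geometry becomes a question of trans addition and regiochemistry. A free propargylic hydroxyl is what steers tin to the correct carbon, so the silyl ether is put on only afterwards.

10 is traced through 9 and 8 to 7 by cutting the C1–C2 bond of a 1,2-diol and adjusting the oxidation level. Glycol cleavage stops at the aldehyde, so oxidation and esterification are separate steps. The aldehyde has no α-hydrogen, so the stereocentre is safe.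

7 is cut at the bond from the quaternary carbon to the alkyne carbon, giving 2 and 3 (via 4, 5 and 6). The quaternary stereocentre is reduced to a trisubstituted epoxide. The forward opening must occur at the tertiary carbon with inversion.

2 is simplified to 1 by removing the epoxide oxygen. The forward epoxidation must select the allylic alkene and the correct face; with the (Z)-alkene of 1 this requires the D-(−)-tartrate.

## Other disconnections considered

Alternative 1: The cut removes two ring bonds at once, C2–C3 and C1–C6 (ring numbering of 23), and leads to methyl coumalate A1 and the enantiopure cyclic enol ether A2.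
- **Forward step:** inverse-demand [4+2] cycloaddition followed by decarboxylation would give the cis-fused bicycle A3.
- **In its favour:** the cyclic dienophile locks the cis relation between the future hydroxyl and the future chain, so both ring stereocentres arise in one step. The methyl group blocks aromatisation. The ester already sits on the linker-bearing carbon. The lactol acetal is a masked aldehyde for the prenyl terminus. No metal is needed.
- **Against it here:** a trisubstituted enol ether is a sluggish dienophile. The usual routes to 2-alkoxydihydropyrans give the racemate, so A2 needs a resolution. The facial sense rests on the acetal centre alone. The extra ring alkene of A3 must be hydrogenated next to a dienoate without touching the alkene that is kept.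
- **Comparison:** structurally A3 is the better, since it maps C1 and C2 together, whereas the chosen plan sets them in two separate events (steps 1–2 and step 10). Mechanistically it is a thermal pericyclic step against an organometallic one. On step count A3 should reach 19 in about five operations and is the better, provided A2 is available enantiopure. The chosen plan is the better on certainty of absolute configuration, because all three stereocentres come from catalytic asymmetric reactions of predictable sense.

Alternative 2: The cut is a retro-enyne metathesis in each half (the ring C3=C4 bond and the exocyclic CH=CH bond), leading to the acyclic diene-diyne A5, an isomer of the bis(silyl ether) A4.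
- **Forward step:** a ruthenium carbene (second-generation Grubbs catalyst) would close both rings and form the tetraene in one isomerisation, and desilylation of A4 would finish the synthesis.
- **In its favour:** maximal late convergence, full atom economy, and no stoichiometric chromium or tin.
- **Against it here:** the alkenes of the central diene sit directly on the quaternary carbons and are hindered. The mechanism does not fix the geometry of the new exocyclic CH=CH bonds. The diene can enter competing exo and endo pathways or oligomerise. A5 already holds all six stereocentres, including both quaternary ones, so the hardest task is only postponed.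
- **Comparison:** on the endgame the alternative is the better, since one step replaces ring closure, two olefinations and the coupling. Structurally it is the equal of the chosen plan, because the same stereocentres must be made by similar chemistry beforehand. Mechanistically the chosen plan is the safer: its ring closure is intramolecular and forms one defined bond, and its alkene geometries are set by E-selective olefinations.

Alternative 3: The cut removes the two ring bonds to C4 (retro one-carbon insertion), leading to the cyclopentene A7, which can be traced to the prochiral dione A8.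
- **Forward step:** dibromocarbene addition and electrocyclic opening would give the dibromocyclohexene A6.
- **In its favour:** the reagents are cheap. Desymmetrising reduction of A8 would set C1 and C2 together in one well-established step, a point on which it is the equal or the better of the chosen plan. The vinylic bromide of A6 lands on the linker-bearing carbon, so a twofold coupling with a four-carbon linchpin could replace both olefinations.
- **Against it here:** the allyl cation from ring opening can capture bromide at either end, which can misplace the alkene. The allylic bromide must then be removed without transposing the alkene or touching the vinylic bromide. A ketone-to-alkene conversion is needed to reach A7. The acetal chain still has to be converted to the prenyl group and epoxidised.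
- **Comparison:** structurally it introduces the linker carbon late, where the chosen plan carries it from step 2. Mechanistically it depends on cation regiochemistry, where the chosen plan has a regiochemically unambiguous reductive elimination (both cyclopropane CH2 groups are equivalent). On step count it is at best equal and probably longer.

Key step: step 9

Remark on the chemistry: the trans-hydrostannation is steered by a free propargylic hydroxyl. The alkyne is therefore brought in as its trimethylsilyl ether, which is shed on work-up of step 2, and the tert-butyldimethylsilyl group is attached only after iodination.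

## Route

Step 1
Reactants: 1 nerol
Product: 2 [(2R,3S)-3-methyl-3-(4-methylpent-3-en-1-yl)oxiran-2-yl]methanol
Conditions: Ti(OiPr)4 (cat.), D-(−)-diethyl tartrate (cat.), tBuOOH, 4 Å molecular sieves, CH2Cl2, −20 °C
Reagents that add atoms: tert-butyl hydroperoxide, CC(C)(C)OO
Why: Sharpless asymmetric epoxidation; the titanium tartrate binds the allylic hydroxyl, so only the 2,3-alkene reacts and the distal alkene is left, and the D-(−)-tartrate delivers oxygen to the face that gives the (2R,3S)-epoxide, whose C3 becomes the quaternary carbon.

Step 2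
Reactants: 2 [(2R,3S)-3-methyl-3-(4-methylpent-3-en-1-yl)oxiran-2-yl]methanol; 3 trimethyl(prop-2-yn-1-yloxy)silane
Product: 7 (2S,3S)-3-(3-hydroxyprop-1-yn-1-yl)-3,7-dimethyloct-6-ene-1,2-diol, via lithium acetylide 4 (not isolated), via alkynylalane 5 (not isolated), via silyl ether diol 6 (not isolated)
Conditions: 3, nBuLi, toluene, 0 °C; Et2AlCl, 0 °C; then 2, 0 °C → rt; aq. KNaC4H4O6; K2CO3 (cat.), MeOH, rt
Reagents that add atoms: none
Why: Alkynylalane opening of a 2,3-epoxy alcohol; the aluminium alkoxide activates the oxirane and the alkynyl group attacks the tertiary C3, which carries most of the positive charge, with inversion, so the quaternary centre forms as (S). Methanolysis on work-up removes the trimethylsilyl group and frees the propargylic hydroxyl needed in step 6.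

Step 3
Reactants: 7 (2S,3S)-3-(3-hydroxyprop-1-yn-1-yl)-3,7-dimethyloct-6-ene-1,2-diol
Product: 8 (2S)-2-(3-hydroxyprop-1-yn-1-yl)-2,6-dimethylhept-5-enal
Conditions: NaIO4, THF/H2O, 0 °C → rt
Reagents that add atoms: none
Why: Periodate glycol cleavage removes C1 as formaldehyde and leaves an aldehyde with no α-hydrogen, so the stereocentre cannot epimerise; alkene, alkyne and the isolated primary alcohol are inert.

Step 4
Reactants: 8 (2S)-2-(3-hydroxyprop-1-yn-1-yl)-2,6-dimethylhept-5-enal
Product: 9 (2S)-2-(3-hydroxyprop-1-yn-1-yl)-2,6-dimethylhept-5-enoic acid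
Conditions: NaClO2, NaH2PO4, 2-methylbut-2-ene, tBuOH/H2O, 0 °C → rt
Reagents that add atoms: sodium chlorite, [Na+].[O-]Cl=O
Why: Pinnick oxidation is selective for the aldehyde; the alkene scavenger removes hypochlorous acid, which protects the trisubstituted alkene, and the propargylic alcohol is not oxidised.

Step 5
Reactants: 9 (2S)-2-(3-hydroxyprop-1-yn-1-yl)-2,6-dimethylhept-5-enoic acid
Product: 10 methyl (2S)-2-(3-hydroxyprop-1-yn-1-yl)-2,6-dimethylhept-5-enoate
Conditions: MeI, K2CO3, DMF, rt
Reagents that add atoms: iodomethane, CI
Why: O-alkylation of the carboxylate is not slowed by the neighbouring quaternary carbon, unlike Fischer esterification, and the neutral alcohol is not methylated under carbonate.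

Step 6
Reactants: 10 methyl (2S)-2-(3-hydroxyprop-1-yn-1-yl)-2,6-dimethylhept-5-enoate
Product: 12 methyl (2S)-2-[(1Z)-3-hydroxy-2-iodoprop-1-en-1-yl]-2,6-dimethylhept-5-enoate, via alkenylstannane 11 (not isolated)
Conditions: Bu3SnH, [Cp*RuCl]4 (cat.), CH2Cl2, rt; then I2, 0 °C
Reagents that add atoms: iodine, II
Why: Ruthenium-catalysed trans-hydrostannation; the free propargylic hydroxyl hydrogen-bonds to the chloride ligand and steers tin to the proximal alkyne carbon, and trans addition places tin cis to the quaternary carbon. Iododestannation proceeds with retention and is much faster than any reaction of iodine with the isolated alkene.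

Step 7
Reactants: 12 methyl (2S)-2-[(1Z)-3-hydroxy-2-iodoprop-1-en-1-yl]-2,6-dimethylhept-5-enoate
Product: 13 methyl (2S)-2-[(1Z)-3-(tert-butyldimethylsilyloxy)-2-iodoprop-1-en-1-yl]-2,6-dimethylhept-5-enoate
Conditions: TBSCl, imidazole, CH2Cl2, 0 °C → rt
Reagents that add atoms: tert-butyldimethylsilyl chloride, CC(C)(C)[Si](C)(C)Cl
Why: Standard silylation of a primary alcohol; the ether keeps the hydroxyl away from the Grignard reagent in step 8 and from palladium in step 9.

Step 8
Reactants: 13 methyl (2S)-2-[(1Z)-3-(tert-butyldimethylsilyloxy)-2-iodoprop-1-en-1-yl]-2,6-dimethylhept-5-enoate; 14 ethylmagnesium bromide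
Product: 15 1-[(2Z,4S)-1-(tert-butyldimethylsilyloxy)-2-iodo-4,8-dimethylnona-2,7-dien-4-yl]cyclopropan-1-ol
Conditions: EtMgBr (slow addition), Ti(OiPr)4 (0.5 equiv), THF, 0 °C → rt
Reagents that add atoms: none
Why: Kulinkovich cyclopropanation; the titanacyclopropane made from 14 acts as a 1,2-dicarbanion and alkylates the ester carbonyl twice. Slow addition keeps free Grignard reagent low, so the vinylic iodide and the silyl ether should remain spectators.

Step 9
Reactants: 15 1-[(2Z,4S)-1-(tert-butyldimethylsilyloxy)-2-iodo-4,8-dimethylnona-2,7-dien-4-yl]cyclopropan-1-ol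
Product: 16 (2S)-4-[(tert-butyldimethylsilyloxy)methyl]-2-methyl-2-(4-methylpent-3-en-1-yl)cyclohex-3-en-1-one
Conditions: Pd(OAc)2 (10 mol%), XPhos (20 mol%), Cs2CO3, toluene, 80 °C
Reagents that add atoms: none
Why: Pd(OAc)2 is reduced in situ to zerovalent palladium, which inserts into the C–I bond with retention of alkene geometry; carbonate deprotonates the cyclopropanol and the alkoxide replaces iodide, giving a six-membered alkenylpalladium alkoxide. Strain-driven β-carbon elimination cleaves one of the two equivalent cyclopropane C–C bonds and gives a divalent palladium homoenolate in a seven-membered palladacycle, and C(sp2)–C(sp3) reductive elimination forms the C4–C5 bond and returns zerovalent palladium. The closest known reaction type is the palladium-catalysed ring-opening cross-coupling of cyclopropanols with aryl and alkenyl halides, here run intramolecularly. The one ring formed, the cyclohexenone, is closed by reductive elimination with contraction of the seven-membered palladacycle to the six-membered carbocycle, not by a polar or radical cyclisation. No stereocentre is created; the quaternary carbon is a spectator that cannot epimerise, and the ring alkene is fixed by the (Z)-iodide from step 6. The selectivity needed is reductive elimination ahead of β-hydride elimination of the homoenolate; the chelated, geminally disubstituted tether (Thorpe–Ingold effect) and the bulky electron-rich biarylphosphine favour it. The silyl ether is a poor leaving group for β-oxygen elimination, and the β,γ-enone cannot move into conjugation through the quaternary carbon.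

Step 10
Reactants: 16 (2S)-4-[(tert-butyldimethylsilyloxy)methyl]-2-methyl-2-(4-methylpent-3-en-1-yl)cyclohex-3-en-1-one
Product: 17 (1R,2S)-4-[(tert-butyldimethylsilyloxy)methyl]-2-methyl-2-(4-methylpent-3-en-1-yl)cyclohex-3-en-1-ol
Conditions: (S)-Me-CBS oxazaborolidine (0.2 equiv), catecholborane, toluene, −78 → −40 °C
Reagents that add atoms: none
Why: Corey–Bakshi–Shibata reduction; the catalyst distinguishes the quaternary C2 (large) from the C6 methylene (small), and the (S)-catalyst delivers hydride to the face that gives the (R)-carbinol, with the hydroxyl cis to the chain. Catecholborane at low temperature does not hydroborate the alkenes.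

Step 11
Reactants: 17 (1R,2S)-4-[(tert-butyldimethylsilyloxy)methyl]-2-methyl-2-(4-methylpent-3-en-1-yl)cyclohex-3-en-1-ol
Product: 18 (1R,2S)-4-(hydroxymethyl)-2-methyl-2-(4-methylpent-3-en-1-yl)cyclohex-3-en-1-ol
Conditions: TBAF, THF, 0 °C → rt
Reagents that add atoms: none
Why: Fluoride cleaves the primary silyl ether; nothing else in the molecule responds to fluoride.

Step 12
Reactants: 18 (1R,2S)-4-(hydroxymethyl)-2-methyl-2-(4-methylpent-3-en-1-yl)cyclohex-3-en-1-ol
Product: 19 (3S,4R)-4-hydroxy-3-methyl-3-(4-methylpent-3-en-1-yl)cyclohex-1-ene-1-carbaldehyde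
Conditions: MnO2, CH2Cl2, rt
Reagents that add atoms: none
Why: MnO2 oxidises only the allylic primary alcohol; the saturated secondary carbinol is untouched, so no protecting group is needed.

Step 13
Reactants: 19 (3S,4R)-4-hydroxy-3-methyl-3-(4-methylpent-3-en-1-yl)cyclohex-1-ene-1-carbaldehyde
Product: 20 (3S,4R)-3-{2-[(2R)-3,3-dimethyloxiran-2-yl]ethyl}-4-hydroxy-3-methylcyclohex-1-ene-1-carbaldehyde
Conditions: D-fructose-derived Shi ketone (0.3 equiv), KHSO5 (as 2KHSO5·KHSO4·K2SO4), K2CO3, Bu4NHSO4, MeCN/CH2(OMe)2–aq. Na2B4O7 buffer, pH 10.5, 0 °C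
Reagents that add atoms: potassium peroxymonosulfate, [K+].[O-]S(=O)(=O)OO
Why: Shi epoxidation; the chiral dioxirane attacks only the electron-rich side-chain alkene, because the ring alkene is deactivated as an enal and shielded by the quaternary carbon. The spiro transition state of the D-fructose-derived ketone gives the (R)-oxirane, which is reagent control, as required for this remote centre.

Step 14
Reactants: 20 (3S,4R)-3-{2-[(2R)-3,3-dimethyloxiran-2-yl]ethyl}-4-hydroxy-3-methylcyclohex-1-ene-1-carbaldehyde
Product: 21 (1R,2S)-2-{2-[(2R)-3,3-dimethyloxiran-2-yl]ethyl}-4-[(E)-2-iodoethenyl]-2-methylcyclohex-3-en-1-ol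
Conditions: CrCl2, CHI3, THF/1,4-dioxane, 0 °C → rt
Reagents that add atoms: iodoform, IC(I)I
Why: Takai iodo-olefination; the geminal dichromium species adds to the aldehyde and anti-elimination gives the (E)-alkenyl iodide. Divalent chromium reagents are not basic and tolerate the free hydroxyl.

Step 15
Reactants: 20 (3S,4R)-3-{2-[(2R)-3,3-dimethyloxiran-2-yl]ethyl}-4-hydroxy-3-methylcyclohex-1-ene-1-carbaldehyde
Product: 22 (1R,2S)-2-{2-[(2R)-3,3-dimethyloxiran-2-yl]ethyl}-2-methyl-4-[(E)-2-(4,4,5,5-tetramethyl-1,3,2-dioxaborolan-2-yl)ethenyl]cyclohex-3-en-1-ol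
Conditions: Cl2CHBpin, CrCl2, LiI, THF, rt
Reagents that add atoms: 2-(dichloromethyl)-4,4,5,5-tetramethyl-1,3,2-dioxaborolane, ClC(Cl)B1OC(C)(C)C(C)(C)O1
Why: Takai–Utimoto boryl-olefination, the boron counterpart of step 14; the same chromium carbenoid mechanism gives the (E)-alkenylboronate from the same aldehyde.

Step 16
Reactants: 21 (1R,2S)-2-{2-[(2R)-3,3-dimethyloxiran-2-yl]ethyl}-4-[(E)-2-iodoethenyl]-2-methylcyclohex-3-en-1-ol; 22 (1R,2S)-2-{2-[(2R)-3,3-dimethyloxiran-2-yl]ethyl}-2-methyl-4-[(E)-2-(4,4,5,5-tetramethyl-1,3,2-dioxaborolan-2-yl)ethenyl]cyclohex-3-en-1-ol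
Product: 23 (1R,1′R,2S,2′S)-4,4′-[(1E,3E)-buta-1,3-diene-1,4-diyl]bis(2-{2-[(2R)-3,3-dimethyloxiran-2-yl]ethyl}-2-methylcyclohex-3-en-1-ol)
Conditions: Pd(PPh3)4 (cat.), aq. K3PO4, THF, 40 °C, degassed, dark
Reagents that add atoms: none
Why: Suzuki–Miyaura coupling of an alkenyl iodide with an alkenylboronate proceeds with retention at both partners, so the (E,E)-linker forms under mild basic conditions that leave epoxides and hydroxyls alone.

## Compound list

1 | nerol, (2Z)-3,7-dimethylocta-2,6-dien-1-ol | CC(C)=CCC/C(C)=C\CO | starting material
2 | [(2R,3S)-3-methyl-3-(4-methylpent-3-en-1-yl)oxiran-2-yl]methanol | CC(C)=CCC[C@]1(C)O[C@@H]1CO | intermediate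
3 | trimethyl(prop-2-yn-1-yloxy)silane | C#CCO[Si](C)(C)C | starting material
4 | lithium 3-(trimethylsilyloxy)prop-1-yn-1-ide | [Li]C#CCO[Si](C)(C)C | intermediate (not isolated)
5 | diethyl[3-(trimethylsilyloxy)prop-1-yn-1-yl]alane | CC[Al](CC)C#CCO[Si](C)(C)C | intermediate (not isolated)
6 | (2S,3S)-3,7-dimethyl-3-[3-(trimethylsilyloxy)prop-1-yn-1-yl]oct-6-ene-1,2-diol | CC(C)=CCC[C@@](C)(C#CCO[Si](C)(C)C)[C@H](O)CO | intermediate (not isolated)
7 | (2S,3S)-3-(3-hydroxyprop-1-yn-1-yl)-3,7-dimethyloct-6-ene-1,2-diol | CC(C)=CCC[C@@](C)(C#CCO)[C@H](O)CO | intermediate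
8 | (2S)-2-(3-hydroxyprop-1-yn-1-yl)-2,6-dimethylhept-5-enal | CC(C)=CCC[C@@](C)(C#CCO)C=O | intermediate
9 | (2S)-2-(3-hydroxyprop-1-yn-1-yl)-2,6-dimethylhept-5-enoic acid | CC(C)=CCC[C@@](C)(C#CCO)C(=O)O | intermediate
10 | methyl (2S)-2-(3-hydroxyprop-1-yn-1-yl)-2,6-dimethylhept-5-enoate | CC(C)=CCC[C@@](C)(C#CCO)C(=O)OC | intermediate
11 | methyl (2S)-2-[(1Z)-3-hydroxy-2-(tributylstannyl)prop-1-en-1-yl]-2,6-dimethylhept-5-enoate | CC(C)=CCC[C@@](C)(/C=C(\[Sn](CCCC)(CCCC)CCCC)CO)C(=O)OC | intermediate (not isolated)
12 | methyl (2S)-2-[(1Z)-3-hydroxy-2-iodoprop-1-en-1-yl]-2,6-dimethylhept-5-enoate | CC(C)=CCC[C@@](C)(/C=C(\I)CO)C(=O)OC | intermediate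
13 | methyl (2S)-2-[(1Z)-3-(tert-butyldimethylsilyloxy)-2-iodoprop-1-en-1-yl]-2,6-dimethylhept-5-enoate | CC(C)=CCC[C@@](C)(/C=C(\I)CO[Si](C)(C)C(C)(C)C)C(=O)OC | intermediate
14 | ethylmagnesium bromide | CC[Mg]Br | starting material
15 | 1-[(2Z,4S)-1-(tert-butyldimethylsilyloxy)-2-iodo-4,8-dimethylnona-2,7-dien-4-yl]cyclopropan-1-ol | CC(C)=CCC[C@@](C)(/C=C(\I)CO[Si](C)(C)C(C)(C)C)C1(O)CC1 | intermediate
16 | (2S)-4-[(tert-butyldimethylsilyloxy)methyl]-2-methyl-2-(4-methylpent-3-en-1-yl)cyclohex-3-en-1-one | CC(C)=CCC[C@@]1(C)C=C(CO[Si](C)(C)C(C)(C)C)CCC1=O | intermediate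
17 | (1R,2S)-4-[(tert-butyldimethylsilyloxy)methyl]-2-methyl-2-(4-methylpent-3-en-1-yl)cyclohex-3-en-1-ol | CC(C)=CCC[C@@]1(C)C=C(CO[Si](C)(C)C(C)(C)C)CC[C@H]1O | intermediate
18 | (1R,2S)-4-(hydroxymethyl)-2-methyl-2-(4-methylpent-3-en-1-yl)cyclohex-3-en-1-ol | CC(C)=CCC[C@@]1(C)C=C(CO)CC[C@H]1O | intermediate
19 | (3S,4R)-4-hydroxy-3-methyl-3-(4-methylpent-3-en-1-yl)cyclohex-1-ene-1-carbaldehyde | CC(C)=CCC[C@@]1(C)C=C(C=O)CC[C@H]1O | intermediate
20 | (3S,4R)-3-{2-[(2R)-3,3-dimethyloxiran-2-yl]ethyl}-4-hydroxy-3-methylcyclohex-1-ene-1-carbaldehyde | CC1(C)O[C@@H]1CC[C@@]1(C)C=C(C=O)CC[C@H]1O | intermediate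
21 | (1R,2S)-2-{2-[(2R)-3,3-dimethyloxiran-2-yl]ethyl}-4-[(E)-2-iodoethenyl]-2-methylcyclohex-3-en-1-ol | CC1(C)O[C@@H]1CC[C@@]1(C)C=C(/C=C/I)CC[C@H]1O | intermediate
22 | (1R,2S)-2-{2-[(2R)-3,3-dimethyloxiran-2-yl]ethyl}-2-methyl-4-[(E)-2-(4,4,5,5-tetramethyl-1,3,2-dioxaborolan-2-yl)ethenyl]cyclohex-3-en-1-ol | CC1(C)O[C@@H]1CC[C@@]1(C)C=C(/C=C/B2OC(C)(C)C(C)(C)O2)CC[C@H]1O | intermediate
23 | (1R,1′R,2S,2′S)-4,4′-[(1E,3E)-buta-1,3-diene-1,4-diyl]bis(2-{2-[(2R)-3,3-dimethyloxiran-2-yl]ethyl}-2-methylcyclohex-3-en-1-ol) | CC1(C)O[C@@H]1CC[C@@]1(C)C=C(/C=C/C=C/C2=C[C@](C)(CC[C@H]3OC3(C)C)[C@H](O)CC2)CC[C@H]1O | target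

## Step count and least certain steps

Total step count: 16. Longest linear sequence: 15 (steps 1–13, then step 14 or 15, then step 16).

**Step 9 (key step).** The most likely failure is β-hydride elimination of the palladium homoenolate, or hydrodeiodination, outrunning reductive elimination; the carbon chain then ends as an acyclic enone with a reduced alkene. The fallback makes the same C4–C5 bond by an intramolecular B-alkyl Suzuki–Miyaura coupling. It sets out from 13 and so also bypasses the cyclopropanol. iBu2AlH (CH2Cl2, −78 °C) should give the aldehyde F1. CH2=CHMgBr should add to give the allylic alcohol F2 as both carbinol epimers. 9-Borabicyclo[3.3.1]nonane should hydroborate the terminal vinyl group selectively to the alkylborane F3. Pd(dppf)Cl2, AsPh3 and Cs2CO3 in DMF/THF/water should close the ring to the cyclohexenol F4. Dess–Martin oxidation merges both epimers and comes back to the route at 16.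

**Step 8.** The neighbouring quaternary carbon slows attack on the ester, and forcing the reaction invites loss of the vinylic iodide by iodine–magnesium exchange or reduction by low-valent titanium. The fallback builds the cyclopropanol by enol-ether cyclopropanation and sets out from 13. Cp2Ti(μ-Cl)(μ-CH2)AlMe2 should methylenate the ester to the enol ether F5. Mild aqueous acid should give the methyl ketone F6. LiN(iPr)2 and Me3SiCl should give the silyl enol ether F7, which can only form on the methyl side. Et2Zn/CH2I2 (Simmons–Smith, Furukawa variant) should cyclopropanate this most electron-rich alkene to the silyloxycyclopropane F8. K2CO3 in methanol comes back to the route at 15.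

**Step 13.** The formyl group may be over-oxidised by peroxymonosulfate, or the enal may degrade in the basic medium, before the side-chain alkene is consumed. The fallback moves the epoxidation to a stage without an aldehyde and sets out from 17. There the ring alkene is distinguished from the side-chain alkene only by the shielding quaternary carbon and the inductive effect of the allylic silyl ether. Shi epoxidation should give the epoxy silyl ether F9, TBAF the epoxy diol F10, and MnO2 comes back to the route at 20.

**Step 14 (the same concern applies to step 15).** Lewis-acidic trivalent chromium salts may trigger opening of the oxirane, in particular attack by the cis-hydroxyl to form a cyclic ether; incomplete E-selectivity is a lesser concern. The fallback avoids chromium and the iodide partner altogether and sets out from 20. A boron–Wittig olefination (CH2(Bpin)2, lithium 2,2,6,6-tetramethylpiperidide, THF, −78 °C) should give 22. Palladium-catalysed oxidative homocoupling of 22 (Pd(OAc)2, p-benzoquinone, aq. K3PO4, THF) then exploits the symmetry of the target and comes back at 23. This detour makes no compound outside the list (entry F0).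

## Further compounds

F1 | step 9 | (2S)-2-[(1Z)-3-(tert-butyldimethylsilyloxy)-2-iodoprop-1-en-1-yl]-2,6-dimethylhept-5-enal | CC(C)=CCC[C@@](C)(/C=C(\I)CO[Si](C)(C)C(C)(C)C)C=O
F2 | step 9 | (4S,5Z)-7-(tert-butyldimethylsilyloxy)-6-iodo-4-methyl-4-(4-methylpent-3-en-1-yl)hepta-1,5-dien-3-ol, both C3 epimers | CC(C)=CCC[C@@](C)(/C=C(\I)CO[Si](C)(C)C(C)(C)C)C(O)C=C
F3 | step 9 | (4S,5Z)-1-(9-borabicyclo[3.3.1]nonan-9-yl)-7-(tert-butyldimethylsilyloxy)-6-iodo-4-methyl-4-(4-methylpent-3-en-1-yl)hept-5-en-3-ol, both C3 epimers | CC(C)=CCC[C@@](C)(/C=C(\I)CO[Si](C)(C)C(C)(C)C)C(O)CCB1C2CCCC1CCC2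
F4 | step 9 | (2S)-4-[(tert-butyldimethylsilyloxy)methyl]-2-methyl-2-(4-methylpent-3-en-1-yl)cyclohex-3-en-1-ol, both C1 epimers | CC(C)=CCC[C@@]1(C)C=C(CO[Si](C)(C)C(C)(C)C)CCC1O
F5 | step 8 | tert-butyl{[(2Z,4S)-2-iodo-5-methoxy-4-methyl-4-(4-methylpent-3-en-1-yl)hexa-2,5-dien-1-yl]oxy}dimethylsilane | CC(C)=CCC[C@@](C)(/C=C(\I)CO[Si](C)(C)C(C)(C)C)C(=C)OC
F6 | step 8 | (3S,4Z)-6-(tert-butyldimethylsilyloxy)-5-iodo-3-methyl-3-(4-methylpent-3-en-1-yl)hex-4-en-2-one | CC(C)=CCC[C@@](C)(/C=C(\I)CO[Si](C)(C)C(C)(C)C)C(C)=O
F7 | step 8 | tert-butyl{[(2Z,4S)-2-iodo-4-methyl-4-(4-methylpent-3-en-1-yl)-5-(trimethylsilyloxy)hexa-2,5-dien-1-yl]oxy}dimethylsilane | CC(C)=CCC[C@@](C)(/C=C(\I)CO[Si](C)(C)C(C)(C)C)C(=C)O[Si](C)(C)C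
F8 | step 8 | trimethylsilyl ether of 15, tert-butyl{[(2Z,4S)-2-iodo-4,8-dimethyl-4-[1-(trimethylsilyloxy)cyclopropyl]nona-2,7-dien-1-yl]oxy}dimethylsilane | CC(C)=CCC[C@@](C)(/C=C(\I)CO[Si](C)(C)C(C)(C)C)C1(O[Si](C)(C)C)CC1
F9 | step 13 | (1R,2S)-4-[(tert-butyldimethylsilyloxy)methyl]-2-{2-[(2R)-3,3-dimethyloxiran-2-yl]ethyl}-2-methylcyclohex-3-en-1-ol | CC1(C)O[C@@H]1CC[C@@]1(C)C=C(CO[Si](C)(C)C(C)(C)C)CC[C@H]1O
F10 | step 13 | (1R,2S)-2-{2-[(2R)-3,3-dimethyloxiran-2-yl]ethyl}-4-(hydroxymethyl)-2-methylcyclohex-3-en-1-ol | CC1(C)O[C@@H]1CC[C@@]1(C)C=C(CO)CC[C@H]1O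
F0 | step 14 | none | none
A1 | alternative 1 | methyl coumalate, methyl 2-oxo-2H-pyran-5-carboxylate | COC(=O)C1=COC(=O)C=C1
A2 | alternative 1 | (2S)-2-ethoxy-5-methyl-3,4-dihydro-2H-pyran | CCO[C@@H]1CCC(C)=CO1
A3 | alternative 1 | methyl (2S,4aS,8aR)-2-ethoxy-4a-methyl-3,4,4a,8a-tetrahydro-2H-chromene-6-carboxylate | CCO[C@@H]1CC[C@@]2(C)C=C(C(=O)OC)C=C[C@H]2O1
A4 | alternative 2 | bis(tert-butyldimethylsilyl) ether of 23 | CC1(C)O[C@@H]1CC[C@@]1(C)C=C(/C=C/C=C/C2=C[C@](C)(CC[C@H]3OC3(C)C)[C@H](O[Si](C)(C)C(C)(C)C)CC2)CC[C@H]1O[Si](C)(C)C(C)(C)C
A5 | alternative 2 | (5R,6S,7E,9E,11S,12R)-5,12-bis(tert-butyldimethylsilyloxy)-6,11-bis{2-[(2R)-3,3-dimethyloxiran-2-yl]ethyl}-6,11-dimethylhexadeca-7,9-diene-1,15-diyne | CC1(C)O[C@@H]1CC[C@@]([C@H](O[Si](C)(C)C(C)(C)C)CCC#C)(C)/C=C/C=C/[C@](C)(CC[C@H]1OC1(C)C)[C@H](O[Si](C)(C)C(C)(C)C)CCC#C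
A6 | alternative 3 | tert-butyl{[(1R,2S)-4,5-dibromo-2-(3,3-dimethoxypropyl)-2-methylcyclohex-3-en-1-yl]oxy}dimethylsilane, mixture at C5 | COC(OC)CC[C@@]1(C)C=C(Br)C(Br)C[C@H]1O[Si](C)(C)C(C)(C)C
A7 | alternative 3 | tert-butyl{[(1R,2S)-2-(3,3-dimethoxypropyl)-2-methylcyclopent-3-en-1-yl]oxy}dimethylsilane | COC(OC)CC[C@@]1(C)C=CC[C@H]1O[Si](C)(C)C(C)(C)C
A8 | alternative 3 | 2-(3,3-dimethoxypropyl)-2-methylcyclopentane-1,3-dione | COC(OC)CCC1(C)C(=O)CCC1=O
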